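The route rests on disconnecting the O–C2 bond of the 2,2-dimethylchroman fused to ring B across C4'–C5'. In one operation, mild acid joins the free 4'-hydroxyl to the tertiary carbon of the 5'-prenyl group. This exploits the fact that O4' is the only hydroxyl ortho to a prenyl group, whereas the 6'-prenyl lies between C1' and C5'. The substrate is the 8-(1,1-dimethylallyl)-5',6'-diprenyl flavonol with free 3-, 3'- and 4'-hydroxyls, carried as its 5,7-diallyl ether so that O7 cannot add to the vinyl group at C8. It is built from a diprenylbenzaldehyde and a ring A acetophenone by aldol condensation and oxidative cyclisation.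

Key step: step 11

Assumption: the target is taken exactly as drawn in the SMILES (achiral; 2-methylbut-3-en-2-yl at C8, prenyl at C6', chroman across O4'–C5'), and tributyl(3-methylbut-2-enyl)stannane is taken as a purchasable reagent.

Step 1
Reactants: 1 5-bromovanillin (3-bromo-4-hydroxy-5-methoxybenzaldehyde)
Product: 2 2,3-dibromo-4-hydroxy-5-methoxybenzaldehyde
Conditions: Br2, Fe powder (cat.), AcOH, 25 → 50 °C
Reagents that add atoms: bromine, BrBr
Why: Electrophilic aromatic bromination should take the free position para to the methoxy group, because the other free carbon is only ortho-activated and is wedged between the formyl and methoxy groups.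

Step 2
Reactants: 2 2,3-dibromo-4-hydroxy-5-methoxybenzaldehyde
Product: 3 2,3-dibromo-4,5-dihydroxybenzaldehyde
Conditions: BBr3, CH2Cl2, −78 → 25 °C; then H2O
Reagents that add atoms: none
Why: Lewis-acid ether cleavage with BBr3 should remove the methyl group by bromide attack on the boron-bound ether and free the catechol on hydrolysis, the aldehyde and the aryl bromides being inert at this temperature.

Step 3
Reactants: 3 2,3-dibromo-4,5-dihydroxybenzaldehyde
Product: 4 2,3-dibromo-4,5-bis(methoxymethoxy)benzaldehyde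
Conditions: MOMCl, K2CO3, acetone, 25 → 50 °C
Reagents that add atoms: chloromethyl methyl ether, COCCl
Why: Williamson-type O-alkylation of the two phenoxides should give the bis(methoxymethyl) ether, a pair of acetals that tolerates palladium catalysis, KOH and alkaline peroxide and leaves under dilute acid.

Step 4
Reactants: 4 2,3-dibromo-4,5-bis(methoxymethoxy)benzaldehyde; 5 tributyl(3-methylbut-2-enyl)stannane
Product: 6 4,5-bis(methoxymethoxy)-2,3-bis(3-methylbut-2-enyl)benzaldehyde
Conditions: Pd(PPh3)4 (10 mol %), DMF, 100 °C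
Reagents that add atoms: 5 tributyl(3-methylbut-2-enyl)stannane, CCCC[Sn](CCCC)(CCCC)CC=C(C)C
Why: A twofold Stille coupling should replace both bromides, since zerovalent palladium inserts into each C–Br bond (first the one ortho to the formyl group), the allylstannane transmetalates and reductive elimination at the unsubstituted allyl terminus gives linear prenyl groups, as is usual for prenylstannanes.

Step 5
Reactants: 7 2,4,6-trihydroxyacetophenone; 8 prenyl bromide (1-bromo-3-methylbut-2-ene)
Product: 9 1-[2,6-dihydroxy-4-(3-methylbut-2-enyloxy)phenyl]ethanone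
Conditions: K2CO3 (1 equiv), acetone, 25 °C
Reagents that add atoms: 8 prenyl bromide, CC(C)=CCBr
Why: Williamson ether synthesis with one equivalent of halide should select the 4-hydroxyl, which is the most acidic and the only one not held in a hydrogen bond to the acetyl group.

Step 6
Reactants: 9 1-[2,6-dihydroxy-4-(3-methylbut-2-enyloxy)phenyl]ethanone
Product: 11 1-[2,4,6-trihydroxy-3-(2-methylbut-3-en-2-yl)phenyl]ethanone, via ortho-dienone 10 (not isolated)
Conditions: PhNEt2, 170 °C, sealed tube
Reagents that add atoms: none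
Why: The aromatic Claisen rearrangement should shift the allyl unit with inversion onto C3 (C3 and C5 are equivalent, and the para carbon bears the acetyl group, so no Cope relay can aromatise) to give dienone 10, whose enolisation restores the phenol, while the basic solvent holds back addition of the new ortho hydroxyls to the vinyl group.

Step 7
Reactants: 11 1-[2,4,6-trihydroxy-3-(2-methylbut-3-en-2-yl)phenyl]ethanone
Product: 12 1-[2-hydroxy-3-(2-methylbut-3-en-2-yl)-4,6-bis(prop-2-enyloxy)phenyl]ethanone
Conditions: allyl bromide (2.1 equiv), K2CO3, acetone, 45 °C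
Reagents that add atoms: allyl bromide, C=CCBr
Why: Williamson ether synthesis should alkylate the 4-hydroxyl and then the 6-hydroxyl, whereas the 2-hydroxyl, chelated to the acetyl group and crowded by the quaternary carbon, stays free and so directs the later pyranone closure to the side of the tert-prenyl group.

Step 8
Reactants: 12 1-[2-hydroxy-3-(2-methylbut-3-en-2-yl)-4,6-bis(prop-2-enyloxy)phenyl]ethanone; 6 4,5-bis(methoxymethoxy)-2,3-bis(3-methylbut-2-enyl)benzaldehyde
Product: 14 (E)-1-[2-hydroxy-3-(2-methylbut-3-en-2-yl)-4,6-bis(prop-2-enyloxy)phenyl]-3-[4,5-bis(methoxymethoxy)-2,3-bis(3-methylbut-2-enyl)phenyl]prop-2-en-1-one, via aldol adduct 13 (not isolated)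
Conditions: KOH (50% aq.), EtOH, 25 °C
Reagents that add atoms: none
Why: In this Claisen–Schmidt condensation the enolate of the methyl ketone should add to the non-enolisable aldehyde to give aldol 13, and E1cB loss of water then gives the E-enone, with acetals, allyl ethers and isolated alkenes inert to hydroxide.

Step 9
Reactants: 14 (E)-chalcone from step 8
Product: 16 3-hydroxy-2-[4,5-bis(methoxymethoxy)-2,3-bis(3-methylbut-2-enyl)phenyl]-8-(2-methylbut-3-en-2-yl)-5,7-bis(prop-2-enyloxy)chromen-4-one, via trans-dihydroflavonol 15 (not isolated)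
Conditions: H2O2 (30% aq.), NaOH (2 M aq.), MeOH/THF, 0 → 25 °C
Reagents that add atoms: hydrogen peroxide, OO
Why: In the Algar–Flynn–Oyamada reaction hydroperoxide should oxidise the enone while the 2'-phenoxide closes the pyranone at the β-carbon to give dihydroflavonol 15, which alkaline peroxide dehydrogenates to the flavonol, the isolated alkenes being inert to nucleophilic peroxide.

Step 10
Reactants: 16 ring B bis(methoxymethyl) flavonol from step 9
Product: 17 2-[4,5-dihydroxy-2,3-bis(3-methylbut-2-enyl)phenyl]-3-hydroxy-8-(2-methylbut-3-en-2-yl)-5,7-bis(prop-2-enyloxy)chromen-4-one (5,7-diallyl ether of 3,5,7,3',4'-pentahydroxy-8-(1,1-dimethylallyl)-5',6'-diprenylflavone)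
Conditions: HCl (3 M aq.), MeOH/THF, 45 °C
Reagents that add atoms: none
Why: Acid-catalysed acetal exchange with methanol should remove both ring B methoxymethyl groups as dimethoxymethane while the ring A allyl ethers hold, and since alkene protonation is slow in this levelling medium, any chroman formed early would only be the product of step 11.

Step 11
Reactants: 17 5,7-diallyl ether of the diprenyl flavonol (free 3-, 3'- and 4'-hydroxyls)
Product: 18 3-hydroxy-2-[8-hydroxy-2,2-dimethyl-5-(3-methylbut-2-enyl)-3,4-dihydro-2H-chromen-6-yl]-8-(2-methylbut-3-en-2-yl)-5,7-bis(prop-2-enyloxy)chromen-4-one (5,7-di-O-allyl Broussoflavonol E)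
Conditions: TsOH·H2O (10 mol %), PhMe, 40 °C; then NaHCO3 (aq.)
Reagents that add atoms: none
Why: This is an acid-catalysed intramolecular hydroalkoxylation of an ortho-prenylphenol: Markovnikov protonation of the trisubstituted C5' alkene gives a tertiary cation (or its hydrogen-bonded equivalent) that O4' captures to form the O–CMe2 bond. The closest known reaction type is the acid-mediated conversion of ortho-prenylphenols into 2,2-dimethylchromans, long used on prenylated flavonoids. The one new ring, the dihydropyran fused at C4'–C5', closes in a 6-endo-trig mode, both alkene carbons ending inside the ring. No stereocentre is created, so no stereocontrol element is needed. The step needs chemoselection among five alkenes and three free hydroxyls: only O4' is ortho to a prenyl group, the cation of the 6'-prenyl group (flanked by C1' and C5') has no hydroxyl within reach of a five- or six-membered closure and can only revert, and the vinyl and allyl alkenes would give secondary cations and are protonated far more slowly. Capping O7 as the allyl ether removes the only alternative ring closure, addition of O7 to the C8 vinyl group.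

Step 12
Reactants: 18 5,7-di-O-allyl Broussoflavonol E
Product: 19 Broussoflavonol E
Conditions: Pd(PPh3)4 (5 mol %), morpholine, THF, 25 °C, argon
Reagents that add atoms: none
Why: In this palladium-catalysed deallylation of Tsuji–Trost type, zerovalent palladium should ionise each aryl allyl ether to a π-allyl complex and a phenoxide, morpholine takes up the allyl unit, and the prenyl, tert-prenyl and chroman units, which have no allylic leaving group, are left alone.

Compound list

1 | 5-bromovanillin (3-bromo-4-hydroxy-5-methoxybenzaldehyde) | COc1cc(C=O)cc(Br)c1O | starting material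
2 | 2,3-dibromo-4-hydroxy-5-methoxybenzaldehyde | COc1cc(C=O)c(Br)c(Br)c1O | intermediate
3 | 2,3-dibromo-4,5-dihydroxybenzaldehyde | O=Cc1cc(O)c(O)c(Br)c1Br | intermediate
4 | 2,3-dibromo-4,5-bis(methoxymethoxy)benzaldehyde | O=Cc1cc(OCOC)c(OCOC)c(Br)c1Br | intermediate
5 | tributyl(3-methylbut-2-enyl)stannane | CCCC[Sn](CCCC)(CCCC)CC=C(C)C | starting material
6 | 4,5-bis(methoxymethoxy)-2,3-bis(3-methylbut-2-enyl)benzaldehyde | O=Cc1cc(OCOC)c(OCOC)c(CC=C(C)C)c1CC=C(C)C | intermediate
7 | 2,4,6-trihydroxyacetophenone | CC(=O)c1c(O)cc(O)cc1O | starting material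
8 | prenyl bromide (1-bromo-3-methylbut-2-ene) | CC(C)=CCBr | starting material
9 | 1-[2,6-dihydroxy-4-(3-methylbut-2-enyloxy)phenyl]ethanone | CC(=O)c1c(O)cc(OCC=C(C)C)cc1O | intermediate
10 | 4-acetyl-3,5-dihydroxy-6-(2-methylbut-3-en-2-yl)cyclohexa-2,4-dien-1-one (racemic ortho-dienone, not isolated) | CC(=O)C1=C(O)C(C(C)(C)C=C)C(=O)C=C1O | intermediate
11 | 1-[2,4,6-trihydroxy-3-(2-methylbut-3-en-2-yl)phenyl]ethanone | CC(=O)c1c(O)cc(O)c(C(C)(C)C=C)c1O | intermediate
12 | 1-[2-hydroxy-3-(2-methylbut-3-en-2-yl)-4,6-bis(prop-2-enyloxy)phenyl]ethanone | CC(=O)c1c(OCC=C)cc(OCC=C)c(C(C)(C)C=C)c1O | intermediate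
13 | 3-hydroxy-1-[2-hydroxy-3-(2-methylbut-3-en-2-yl)-4,6-bis(prop-2-enyloxy)phenyl]-3-[4,5-bis(methoxymethoxy)-2,3-bis(3-methylbut-2-enyl)phenyl]propan-1-one (racemic aldol adduct, not isolated) | CC(C)=CCc1c(CC=C(C)C)c(OCOC)c(OCOC)cc1C(O)CC(=O)c1c(OCC=C)cc(OCC=C)c(C(C)(C)C=C)c1O | intermediate
14 | (E)-1-[2-hydroxy-3-(2-methylbut-3-en-2-yl)-4,6-bis(prop-2-enyloxy)phenyl]-3-[4,5-bis(methoxymethoxy)-2,3-bis(3-methylbut-2-enyl)phenyl]prop-2-en-1-one | CC(C)=CCc1c(CC=C(C)C)c(OCOC)c(OCOC)cc1/C=C/C(=O)c1c(OCC=C)cc(OCC=C)c(C(C)(C)C=C)c1O | intermediate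
15 | trans-3-hydroxy-2-[4,5-bis(methoxymethoxy)-2,3-bis(3-methylbut-2-enyl)phenyl]-8-(2-methylbut-3-en-2-yl)-5,7-bis(prop-2-enyloxy)chroman-4-one (racemic, (2R,3R) enantiomer drawn; not isolated) | CC(C)=CCc1c(CC=C(C)C)c(OCOC)c(OCOC)cc1[C@H]1Oc2c(C(C)(C)C=C)c(OCC=C)cc(OCC=C)c2C(=O)[C@@H]1O | intermediate
16 | 3-hydroxy-2-[4,5-bis(methoxymethoxy)-2,3-bis(3-methylbut-2-enyl)phenyl]-8-(2-methylbut-3-en-2-yl)-5,7-bis(prop-2-enyloxy)chromen-4-one | CC(C)=CCc1c(CC=C(C)C)c(OCOC)c(OCOC)cc1-c1oc2c(C(C)(C)C=C)c(OCC=C)cc(OCC=C)c2c(=O)c1O | intermediate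
17 | 2-[4,5-dihydroxy-2,3-bis(3-methylbut-2-enyl)phenyl]-3-hydroxy-8-(2-methylbut-3-en-2-yl)-5,7-bis(prop-2-enyloxy)chromen-4-one | CC(C)=CCc1c(CC=C(C)C)c(O)c(O)cc1-c1oc2c(C(C)(C)C=C)c(OCC=C)cc(OCC=C)c2c(=O)c1O | intermediate
18 | 3-hydroxy-2-[8-hydroxy-2,2-dimethyl-5-(3-methylbut-2-enyl)-3,4-dihydro-2H-chromen-6-yl]-8-(2-methylbut-3-en-2-yl)-5,7-bis(prop-2-enyloxy)chromen-4-one | CC(C)=CCc1c2CCC(C)(C)Oc2c(O)cc1-c1oc2c(C(C)(C)C=C)c(OCC=C)cc(OCC=C)c2c(=O)c1O | intermediate
19 | Broussoflavonol E (3,5,7-trihydroxy-2-[8-hydroxy-2,2-dimethyl-5-(3-methylbut-2-enyl)-3,4-dihydro-2H-chromen-6-yl]-8-(2-methylbut-3-en-2-yl)chromen-4-one) | C=CC(C)(C)c1c(O)cc(O)c2c(=O)c(O)c(-c3cc(O)c4c(c3CC=C(C)C)CCC(C)(C)O4)oc12 | target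

Total step count: 12. Longest linear sequence: 9 steps (1 to 19 through steps 1–4 and 8–12); the ring A branch (steps 5–7) joins at step 8.

Steps most likely to fail

Step 11. Reversible ionisation of the 6'-prenyl group may outrun ring closure, so that double-bond migration or hydration of that group, or stalled conversion, erodes the product. The fallback moves the ring closure ahead of flavonol formation and sets out from chalcone 14. Dilute HCl in MeOH/THF would remove the two acetals to give (E)-1-[2-hydroxy-3-(2-methylbut-3-en-2-yl)-4,6-bis(prop-2-enyloxy)phenyl]-3-[4,5-dihydroxy-2,3-bis(3-methylbut-2-enyl)phenyl]prop-2-en-1-one F1. Catalytic TsOH·H2O in toluene would then close the chroman on this less polar, non-chelating substrate to give (E)-1-[2-hydroxy-3-(2-methylbut-3-en-2-yl)-4,6-bis(prop-2-enyloxy)phenyl]-3-[8-hydroxy-2,2-dimethyl-5-(3-methylbut-2-enyl)-3,4-dihydro-2H-chromen-6-yl]prop-2-en-1-one F2. Algar–Flynn–Oyamada oxidation of F2 (H2O2, NaOH, MeOH/THF) would give 18, where the route is rejoined.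

Step 9. Closure of the 2'-phenoxide at the α-carbon (the five-membered, aurone pathway) may compete with closure at the β-carbon, a known tendency of 6'-alkoxychalcones that the ortho-substituted ring B could reinforce. The fallback separates epoxidation from ring closure and sets out from chalcone 14. MOMCl/NaH in DMF would cap the 2'-hydroxyl to give (E)-1-[2-(methoxymethoxy)-3-(2-methylbut-3-en-2-yl)-4,6-bis(prop-2-enyloxy)phenyl]-3-[4,5-bis(methoxymethoxy)-2,3-bis(3-methylbut-2-enyl)phenyl]prop-2-en-1-one F3. H2O2/NaOH would epoxidise the enone with no phenoxide present, giving the racemic trans-epoxide [2-(methoxymethoxy)-3-(2-methylbut-3-en-2-yl)-4,6-bis(prop-2-enyloxy)phenyl]{3-[4,5-bis(methoxymethoxy)-2,3-bis(3-methylbut-2-enyl)phenyl]oxiran-2-yl}methanone F4. Brief treatment with dilute HCl in MeOH/THF at 20 °C would cleave the ketone-flanked acetal preferentially, and the freed phenol would open the protonated epoxide at the benzylic carbon with inversion to give trans-dihydroflavonol 15, now isolated. Alkaline H2O2 would dehydrogenate 15 to flavonol 16, where the route is rejoined.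

Step 6. The freshly formed ortho-(1,1-dimethylallyl)phenol may react on at the rearrangement temperature, by addition of a neighbouring hydroxyl to the vinyl group or by abnormal Claisen isomerisation of the side chain. The fallback keeps every phenol acylated during the rearrangement and sets out from ether 9. Ac2O/pyridine would give 1-[2,6-diacetoxy-4-(3-methylbut-2-enyloxy)phenyl]ethanone F5. Heating F5 with Ac2O and NaOAc in PhNEt2 would effect the Claisen rearrangement with immediate acetylation of the new phenol, giving 1-[2,4,6-triacetoxy-3-(2-methylbut-3-en-2-yl)phenyl]ethanone F6. K2CO3 in MeOH would cleave the three esters and return triol 11.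

Further compounds

F1 | step 11 | (E)-1-[2-hydroxy-3-(2-methylbut-3-en-2-yl)-4,6-bis(prop-2-enyloxy)phenyl]-3-[4,5-dihydroxy-2,3-bis(3-methylbut-2-enyl)phenyl]prop-2-en-1-one | O=C(/C=C/c1cc(O)c(O)c(CC=C(C)C)c1CC=C(C)C)c1c(OCC=C)cc(OCC=C)c(C(C)(C)C=C)c1O
F2 | step 11 | (E)-1-[2-hydroxy-3-(2-methylbut-3-en-2-yl)-4,6-bis(prop-2-enyloxy)phenyl]-3-[8-hydroxy-2,2-dimethyl-5-(3-methylbut-2-enyl)-3,4-dihydro-2H-chromen-6-yl]prop-2-en-1-one | O=C(/C=C/c1cc(O)c2OC(C)(C)CCc2c1CC=C(C)C)c1c(OCC=C)cc(OCC=C)c(C(C)(C)C=C)c1O
F3 | step 9 | (E)-1-[2-(methoxymethoxy)-3-(2-methylbut-3-en-2-yl)-4,6-bis(prop-2-enyloxy)phenyl]-3-[4,5-bis(methoxymethoxy)-2,3-bis(3-methylbut-2-enyl)phenyl]prop-2-en-1-one | O=C(/C=C/c1cc(OCOC)c(OCOC)c(CC=C(C)C)c1CC=C(C)C)c1c(OCC=C)cc(OCC=C)c(C(C)(C)C=C)c1OCOC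
F4 | step 9 | [2-(methoxymethoxy)-3-(2-methylbut-3-en-2-yl)-4,6-bis(prop-2-enyloxy)phenyl]{3-[4,5-bis(methoxymethoxy)-2,3-bis(3-methylbut-2-enyl)phenyl]oxiran-2-yl}methanone (racemic trans-epoxide, one enantiomer drawn) | O=C([C@@H]1O[C@H]1c1cc(OCOC)c(OCOC)c(CC=C(C)C)c1CC=C(C)C)c1c(OCC=C)cc(OCC=C)c(C(C)(C)C=C)c1OCOC
F5 | step 6 | 1-[2,6-diacetoxy-4-(3-methylbut-2-enyloxy)phenyl]ethanone | CC(=O)Oc1cc(OCC=C(C)C)cc(OC(C)=O)c1C(C)=O
F6 | step 6 | 1-[2,4,6-triacetoxy-3-(2-methylbut-3-en-2-yl)phenyl]ethanone | CC(=O)Oc1cc(OC(C)=O)c(C(C)(C)C=C)c(OC(C)=O)c1C(C)=O
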